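**Strategy.** The route rests on cutting the C5–C6 bond (longipinane numbering: C1 enone carbonyl, C4/C11 bridgeheads, C5 and C10 the one-carbon bridges). A vinylketene–alkene cycloaddition first builds the bicyclo[3.1.1]heptane from a farnesoate-like chain and leaves C5 as a cyclobutanone carbonyl, held 1,3-diaxial to the C10 side chain across the four-membered ring. In the key step a tertiary C6 radical on that chain adds to the C5 N-aziridinyl imine; loss of styrene and N2 and hydrogen capture convert the carbonyl carbon into the C5–H methine while closing the seven-membered ring C4–C5–C6–C7–C8–C9–C10. Its precursor already carries both esters and the C7 and C9 stereocentres.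

Key step: step 12

Remark on the chemistry: longipinane locants are used for the tricycles (C2=C3 alkene, C6 gem-dimethyl carbon, C7 isovalerate carbon, C9 senecioate carbon).
Assumption: 1-amino-2-phenylaziridine is a known hydrazine reagent, liberated from its storable acetate salt just before use.
Assumption: (–)-Ipc2BCl (step 3) and the (S,S)-bisphosphoramide (step 7) are the antipodes expected to give 9R and 1S (longipinane locants); the mirror-image reagent is taken if the facial sense proves to be the reverse.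

Step 1
Reactants: 1 3-bromo-3-methylbutan-2-one
Product: 2 3-methyl-3-(phenylselanyl)butan-2-one
Conditions: PhSeH, Et3N, CH2Cl2, 0 °C
Reagents that add atoms: benzeneselenol, [SeH]c1ccccc1
Why: The soft selenolate displaces bromide from the tertiary α-bromo ketone (nucleophilic substitution α to a carbonyl), installing the group that later serves as the C6 radical precursor.

Step 2
Reactants: 3 methyl 3-methylbut-2-enoate
Product: 4 tert-butyl[(1-methoxy-3-methylbuta-1,3-dien-1-yl)oxy]dimethylsilane (C1=C2 geometry not controlled; either isomer serves)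
Conditions: LiN(iPr)2, THF–DMPU, –78 °C; then tert-butyldimethylsilyl chloride
Reagents that add atoms: tert-butyldimethylsilyl chloride, CC(C)(C)[Si](C)(C)Cl
Why: Kinetic γ-deprotonation of the senecioate and O-silylation of the extended enolate should give the silyl dienol ether (silyl ketene acetal formation).

Step 3
Reactants: 5 (2E)-4,4-dimethoxy-2-methylbut-2-enal; 2 3-methyl-3-(phenylselanyl)butan-2-one
Product: 6 (5R,6E)-5-hydroxy-8,8-dimethoxy-2,6-dimethyl-2-(phenylselanyl)oct-6-en-3-one
Conditions: 2, (–)-Ipc2BCl, Et3N, Et2O, 0 °C; then 5, –78 to –20 °C; MeOH–pH 7 buffer work-up without peroxide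
Reagents that add atoms: none
Why: Paterson-type boron aldol reaction in which the enol diisopinocampheylborinate of the methyl ketone adds to the aldehyde under reagent control, which should set the carbinol centre (future C9) as R, while the peroxide-free work-up spares the selenide.

Step 4
Reactants: 6 (5R,6E)-5-hydroxy-8,8-dimethoxy-2,6-dimethyl-2-(phenylselanyl)oct-6-en-3-one; 7 3-methylbut-2-enal
Product: 8 (2E,4R,6R)-6-hydroxy-1,1-dimethoxy-3,7-dimethyl-7-(phenylselanyl)oct-2-en-4-yl 3-methylbut-2-enoate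
Conditions: SmI2 (0.3 equiv) premixed with 7 (6 equiv), THF, –10 °C; then 6
Reagents that add atoms: none
Why: Evans–Tishchenko reduction in which the samarium-bound hemiacetal of 7 delivers hydride to the ketone through a six-membered chair, giving the 1,3-anti diol monoester with the senecioate on the original hydroxyl and the new carbinol (future C7) as R; premixing leaves no divalent samarium to attack the α-selanyl ketone.

Step 5
Reactants: 8 (2E,4R,6R)-6-hydroxy-1,1-dimethoxy-3,7-dimethyl-7-(phenylselanyl)oct-2-en-4-yl 3-methylbut-2-enoate; 9 3-methylbutanoyl chloride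
Product: 10 (2E,4R,6R)-1,1-dimethoxy-3,7-dimethyl-6-(3-methylbutanoyloxy)-7-(phenylselanyl)oct-2-en-4-yl 3-methylbut-2-enoate
Conditions: pyridine, DMAP (cat.), CH2Cl2, 0 °C to rt
Reagents that add atoms: none
Why: DMAP-catalysed acylation of the remaining hindered secondary alcohol places the isovalerate on the future C7 oxygen with no change at any stereocentre.

Step 6
Reactants: 10 (2E,4R,6R)-1,1-dimethoxy-3,7-dimethyl-6-(3-methylbutanoyloxy)-7-(phenylselanyl)oct-2-en-4-yl 3-methylbut-2-enoate
Product: 11 (2E,4R,6R)-3,7-dimethyl-6-(3-methylbutanoyloxy)-1-oxo-7-(phenylselanyl)oct-2-en-4-yl 3-methylbut-2-enoate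
Conditions: PPTS (cat.), acetone–H2O, rt
Reagents that add atoms: water, O
Why: Mild acid hydrolysis of the allylic dimethyl acetal should release the E-enal without touching the two esters (acetal hydrolysis).

Step 7
Reactants: 11 (2E,4R,6R)-3,7-dimethyl-6-(3-methylbutanoyloxy)-1-oxo-7-(phenylselanyl)oct-2-en-4-yl 3-methylbut-2-enoate; 4 tert-butyl[(1-methoxy-3-methylbuta-1,3-dien-1-yl)oxy]dimethylsilane
Product: 12 methyl (2E,5S,6E,8R,10R)-5-hydroxy-3,7,11-trimethyl-8-(3-methylbut-2-enoyloxy)-10-(3-methylbutanoyloxy)-11-(phenylselanyl)dodeca-2,6-dienoate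
Conditions: SiCl4, (S,S)-bisphosphoramide from N,N′-dimethyl-1,1′-binaphthyl-2,2′-diamine (5 mol %), iPr2NEt (10 mol %), CH2Cl2, –78 °C; aq. NaHCO3
Reagents that add atoms: none
Why: Catalytic enantioselective vinylogous Mukaiyama aldol reaction in which the Lewis-base-activated silicon Lewis acid binds the enal and the dienol ether attacks through its γ-carbon, the catalyst setting the new carbinol (future C1) as S.

Step 8
Reactants: 12 methyl (2E,5S,6E,8R,10R)-5-hydroxy-3,7,11-trimethyl-8-(3-methylbut-2-enoyloxy)-10-(3-methylbutanoyloxy)-11-(phenylselanyl)dodeca-2,6-dienoate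
Product: 13 methyl (2E,5S,6E,8R,10R)-5-(tert-butyldimethylsilyloxy)-3,7,11-trimethyl-8-(3-methylbut-2-enoyloxy)-10-(3-methylbutanoyloxy)-11-(phenylselanyl)dodeca-2,6-dienoate
Conditions: TBSOTf, 2,6-lutidine, CH2Cl2, –78 °C
Reagents that add atoms: tert-butyldimethylsilyl trifluoromethanesulfonate, CC(C)(C)[Si](C)(C)OS(=O)(=O)C(F)(F)F
Why: Silylation of the secondary alcohol blocks lactonisation and acylation in the ketene step and keeps a bulky allylic substituent for facial control.

Step 9
Reactants: 13 methyl (2E,5S,6E,8R,10R)-5-(tert-butyldimethylsilyloxy)-3,7,11-trimethyl-8-(3-methylbut-2-enoyloxy)-10-(3-methylbutanoyloxy)-11-(phenylselanyl)dodeca-2,6-dienoate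
Product: 14 (2E,5S,6E,8R,10R)-5-(tert-butyldimethylsilyloxy)-3,7,11-trimethyl-8-(3-methylbut-2-enoyloxy)-10-(3-methylbutanoyloxy)-11-(phenylselanyl)dodeca-2,6-dienoic acid
Conditions: Me3SnOH, ClCH2CH2Cl, 80 °C; dilute aq. HCl work-up
Reagents that add atoms: trimethyltin hydroxide, C[Sn](C)(C)O
Why: Trimethyltin hydroxide should cleave the unhindered methyl ester selectively in the presence of the two secondary alkyl esters (mild chemoselective ester hydrolysis).

Step 10
Reactants: 14 (2E,5S,6E,8R,10R)-5-(tert-butyldimethylsilyloxy)-3,7,11-trimethyl-8-(3-methylbut-2-enoyloxy)-10-(3-methylbutanoyloxy)-11-(phenylselanyl)dodeca-2,6-dienoic acid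
Product: 17 (1R,4S,5R,7R)-4-(tert-butyldimethylsilyloxy)-7-methyl-2-methylidene-7-[(1R,3R)-4-methyl-1-(3-methylbut-2-enoyloxy)-3-(3-methylbutanoyloxy)-4-(phenylselanyl)pentyl]bicyclo[3.1.1]heptan-6-one, via acid chloride 15 (not isolated), via vinylketene 16 (not isolated)
Conditions: 1-chloro-N,N,2-trimethylprop-1-en-1-amine, CH2Cl2, 0 °C; then slow addition to Et3N, toluene, 110 °C, 0.005 M
Reagents that add atoms: none
Why: Intramolecular vinylketene–alkene [2+2] cycloaddition in which the ketene carbonyl carbon bonds to the less substituted alkene carbon and the α-carbon to the fully substituted one to give the bicyclo[3.1.1]heptan-6-one, the E-alkene placing the methyl syn and the side chain anti to the three-carbon bridge, while allylic 1,3-strain between the silyloxy carbinol and the cis methyl fixes the alkene face and hence both bridgeheads and the quaternary carbon; any endocyclic alkene isomer converges at step 14.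

Step 11
Reactants: 17 (1R,4S,5R,7R)-4-(tert-butyldimethylsilyloxy)-7-methyl-2-methylidene-7-[(1R,3R)-4-methyl-1-(3-methylbut-2-enoyloxy)-3-(3-methylbutanoyloxy)-4-(phenylselanyl)pentyl]bicyclo[3.1.1]heptan-6-one
Product: 18 N-(2-phenylaziridin-1-yl)imine of 17 at the C6 ketone (aziridine epimers and C=N isomers, all converging)
Conditions: 1-amino-2-phenylaziridine, AcOH (cat.), MgSO4, CH2Cl2, 0 °C
Reagents that add atoms: 1-amino-2-phenylaziridine, NN1CC1c1ccccc1
Why: The strained, non-enolisable cyclobutanone should condense readily with the hydrazine to give the N-aziridinyl imine (hydrazone formation).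

Step 12
Reactants: 18 N-(2-phenylaziridin-1-yl)imine of 17
Product: 21 (1S,4R,5S,7R,9R,10R,11R)-1-(tert-butyldimethylsilyloxy)-7-(3-methylbutanoyloxy)-9-(3-methylbut-2-enoyloxy)longipin-3(15)-ene (exocyclic CH2 on C3), via tertiary C6 radical 19 (not isolated), via C5 cyclobutyl radical 20 (not isolated)
Conditions: Bu3SnH (syringe pump), AIBN (cat.), benzene, 80 °C, 0.005 M
Reagents that add atoms: none
Why: Bu3Sn• abstracts the phenylselanyl group to give tertiary radical 19, which adds to the C5 carbon of the N-aziridinyl imine; the aminyl radical opens the aziridine, expels styrene and N2, and the C5 radical 20 takes hydrogen from Bu3SnH, so one C–C and one C–H bond replace the former C=O. The closest known reaction type is the tin-hydride-mediated radical cyclisation onto ketone N-aziridinyl imines with consecutive C–C and C–H bond formation, here extended from five- and six- to seven-membered closure. The only ring closed is the seven-membered ring C4–C5–C6–C7–C8–C9–C10, by 7-exo-trig attack of C6 on C5. C5 is the only new stereocentre: the chain hangs from C10 on the cyclobutane face remote from the three-carbon bridge, so C6 can bond only to that face and hydrogen must arrive syn to the bridge (5S), while C7 and C9 are carried in unchanged. The step needs cyclisation to outrun direct reduction of 19; the 1,3-diaxial proximity of C5 and the C10 chain, the reactive C=N acceptor and slow stannane addition at high dilution should secure this, and the carbon radical is never exocyclic to the cyclobutane, which avoids ring opening.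

Step 13
Reactants: 21 (1S,4R,5S,7R,9R,10R,11R)-1-(tert-butyldimethylsilyloxy)-7-(3-methylbutanoyloxy)-9-(3-methylbut-2-enoyloxy)longipin-3(15)-ene
Product: 22 (1S,4R,5S,7R,9R,10R,11R)-7-(3-methylbutanoyloxy)-9-(3-methylbut-2-enoyloxy)longipin-3(15)-en-1-ol
Conditions: HF·pyridine, THF–pyridine, 0 °C to rt
Reagents that add atoms: none
Why: Buffered fluoride desilylation should free the C1 alcohol without ester cleavage or acyl migration.

Step 14
Reactants: 22 (1S,4R,5S,7R,9R,10R,11R)-7-(3-methylbutanoyloxy)-9-(3-methylbut-2-enoyloxy)longipin-3(15)-en-1-ol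
Product: 24 (4R,5S,7R,9R,10R,11R)-7-(3-methylbutanoyloxy)-9-(3-methylbut-2-enoyloxy)longipin-2-en-1-one (target), via exo-methylene ketone 23 (not isolated)
Conditions: Dess–Martin periodinane, CH2Cl2, rt; then DBU (0.2 equiv), rt
Reagents that add atoms: none
Why: Dess–Martin oxidation gives the β,γ-unsaturated ketone, and base then moves the exocyclic double bond into conjugation through the C2 dienolate, the only one possible because bridgehead C11 cannot enolise.

**Compound list**

1 | 3-bromo-3-methylbutan-2-one | CC(=O)C(C)(C)Br | starting material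
2 | 3-methyl-3-(phenylselanyl)butan-2-one | CC(=O)C(C)(C)[Se]c1ccccc1 | intermediate
3 | methyl 3-methylbut-2-enoate | COC(=O)C=C(C)C | starting material
4 | tert-butyl[(1-methoxy-3-methylbuta-1,3-dien-1-yl)oxy]dimethylsilane | COC(O[Si](C)(C)C(C)(C)C)=CC(C)=C | intermediate
5 | (2E)-4,4-dimethoxy-2-methylbut-2-enal | O=C/C(C)=C/C(OC)OC | starting material
6 | (5R,6E)-5-hydroxy-8,8-dimethoxy-2,6-dimethyl-2-(phenylselanyl)oct-6-en-3-one | CC(C)([Se]c1ccccc1)C(=O)C[C@@H](O)/C(C)=C/C(OC)OC | intermediate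
7 | 3-methylbut-2-enal | CC(C)=CC=O | starting material
8 | (2E,4R,6R)-6-hydroxy-1,1-dimethoxy-3,7-dimethyl-7-(phenylselanyl)oct-2-en-4-yl 3-methylbut-2-enoate | CC(C)=CC(=O)O[C@H](C[C@@H](O)C(C)(C)[Se]c1ccccc1)/C(C)=C/C(OC)OC | intermediate
9 | 3-methylbutanoyl chloride | CC(C)CC(=O)Cl | starting material
10 | (2E,4R,6R)-1,1-dimethoxy-3,7-dimethyl-6-(3-methylbutanoyloxy)-7-(phenylselanyl)oct-2-en-4-yl 3-methylbut-2-enoate | CC(C)=CC(=O)O[C@H](C[C@@H](OC(=O)CC(C)C)C(C)(C)[Se]c1ccccc1)/C(C)=C/C(OC)OC | intermediate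
11 | (2E,4R,6R)-3,7-dimethyl-6-(3-methylbutanoyloxy)-1-oxo-7-(phenylselanyl)oct-2-en-4-yl 3-methylbut-2-enoate | CC(C)=CC(=O)O[C@H](C[C@@H](OC(=O)CC(C)C)C(C)(C)[Se]c1ccccc1)/C(C)=C/C=O | intermediate
12 | methyl (2E,5S,6E,8R,10R)-5-hydroxy-3,7,11-trimethyl-8-(3-methylbut-2-enoyloxy)-10-(3-methylbutanoyloxy)-11-(phenylselanyl)dodeca-2,6-dienoate | COC(=O)/C=C(\C)C[C@H](O)/C=C(\C)[C@H](OC(=O)C=C(C)C)C[C@@H](OC(=O)CC(C)C)C(C)(C)[Se]c1ccccc1 | intermediate
13 | 5-O-tert-butyldimethylsilyl ether of 12 | COC(=O)/C=C(\C)C[C@H](O[Si](C)(C)C(C)(C)C)/C=C(\C)[C@H](OC(=O)C=C(C)C)C[C@@H](OC(=O)CC(C)C)C(C)(C)[Se]c1ccccc1 | intermediate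
14 | (2E,5S,6E,8R,10R)-5-(tert-butyldimethylsilyloxy)-3,7,11-trimethyl-8-(3-methylbut-2-enoyloxy)-10-(3-methylbutanoyloxy)-11-(phenylselanyl)dodeca-2,6-dienoic acid | OC(=O)/C=C(\C)C[C@H](O[Si](C)(C)C(C)(C)C)/C=C(\C)[C@H](OC(=O)C=C(C)C)C[C@@H](OC(=O)CC(C)C)C(C)(C)[Se]c1ccccc1 | intermediate
15 | acid chloride of 14 | ClC(=O)/C=C(\C)C[C@H](O[Si](C)(C)C(C)(C)C)/C=C(\C)[C@H](OC(=O)C=C(C)C)C[C@@H](OC(=O)CC(C)C)C(C)(C)[Se]c1ccccc1 | intermediate
16 | vinylketene: (5S,6E,8R,10R)-5-(tert-butyldimethylsilyloxy)-7,11-dimethyl-3-methylidene-8-(3-methylbut-2-enoyloxy)-10-(3-methylbutanoyloxy)-11-(phenylselanyl)dodeca-1,6-dien-1-one | O=C=CC(=C)C[C@H](O[Si](C)(C)C(C)(C)C)/C=C(\C)[C@H](OC(=O)C=C(C)C)C[C@@H](OC(=O)CC(C)C)C(C)(C)[Se]c1ccccc1 | intermediate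
17 | (1R,4S,5R,7R)-4-(tert-butyldimethylsilyloxy)-7-methyl-2-methylidene-7-[(1R,3R)-4-methyl-1-(3-methylbut-2-enoyloxy)-3-(3-methylbutanoyloxy)-4-(phenylselanyl)pentyl]bicyclo[3.1.1]heptan-6-one | C=C1C[C@H](O[Si](C)(C)C(C)(C)C)[C@@H]2C(=O)[C@H]1[C@@]2(C)[C@H](OC(=O)C=C(C)C)C[C@@H](OC(=O)CC(C)C)C(C)(C)[Se]c1ccccc1 | intermediate
18 | N-(2-phenylaziridin-1-yl)imine of 17 | C=C1C[C@H](O[Si](C)(C)C(C)(C)C)[C@@H]2C(=NN3CC3c3ccccc3)[C@H]1[C@@]2(C)[C@H](OC(=O)C=C(C)C)C[C@@H](OC(=O)CC(C)C)C(C)(C)[Se]c1ccccc1 | intermediate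
19 | tertiary C6 radical from 18 | C=C1C[C@H](O[Si](C)(C)C(C)(C)C)[C@@H]2C(=NN3CC3c3ccccc3)[C@H]1[C@@]2(C)[C@H](OC(=O)C=C(C)C)C[C@@H](OC(=O)CC(C)C)[C](C)C | intermediate
20 | C5 cyclobutyl radical of the closed tricycle | CC(C)=CC(=O)O[C@@H]1C[C@@H](OC(=O)CC(C)C)C(C)(C)[C]2[C@H]3[C@@H](O[Si](C)(C)C(C)(C)C)CC(=C)[C@@H]2[C@]31C | intermediate
21 | (1S,4R,5S,7R,9R,10R,11R)-1-(tert-butyldimethylsilyloxy)-7-(3-methylbutanoyloxy)-9-(3-methylbut-2-enoyloxy)longipin-3(15)-ene | CC(C)=CC(=O)O[C@@H]1C[C@@H](OC(=O)CC(C)C)C(C)(C)[C@@H]2[C@H]3[C@@H](O[Si](C)(C)C(C)(C)C)CC(=C)[C@@H]2[C@]31C | intermediate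
22 | (1S,4R,5S,7R,9R,10R,11R)-7-(3-methylbutanoyloxy)-9-(3-methylbut-2-enoyloxy)longipin-3(15)-en-1-ol | CC(C)=CC(=O)O[C@@H]1C[C@@H](OC(=O)CC(C)C)C(C)(C)[C@@H]2[C@H]3[C@@H](O)CC(=C)[C@@H]2[C@]31C | intermediate
23 | (4R,5S,7R,9R,10R,11R)-7-(3-methylbutanoyloxy)-9-(3-methylbut-2-enoyloxy)longipin-3(15)-en-1-one | CC(C)=CC(=O)O[C@@H]1C[C@@H](OC(=O)CC(C)C)C(C)(C)[C@@H]2[C@H]3C(=O)CC(=C)[C@@H]2[C@]31C | intermediate
24 | (4R,5S,7R,9R,10R,11R)-7-(3-methylbutanoyloxy)-9-(3-methylbut-2-enoyloxy)longipin-2-en-1-one | CC(C)=CC(=O)O[C@@H]1C[C@@H](OC(=O)CC(C)C)C(C)(C)[C@@H]2[C@H]3C(=O)C=C(C)[C@@H]2[C@]31C | target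

**Totals.** Total step count: 14. Longest linear sequence: 13 steps (steps 1 and 3 to 14).

**Steps most likely to fail**

1. Step 12 (key step). The tertiary radical may be reduced by the stannane, or the N-aziridinyl imine may fragment thermally, before the slow seven-membered closure onto a hindered C=N takes place. The fallback sets out from 17. Condensation with 4-methylbenzenesulfonohydrazide gives the thermally robust tosylhydrazone F1. Radical cyclisation with Bu3SnH and AIBN at 110 °C under syringe-pump dilution gives the cyclised N′-tosylhydrazine F2, which is isolated. Heating F2 with NaOAc in ethanol eliminates sulfinate and the alkyldiazene loses N2, which installs the C5–H as a separate ionic step and returns to the route at 21.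

2. Step 10. The vinylketene may oligomerise or lose silanol by vinylogous elimination before it adds to an alkene that two allylic oxygens make less nucleophilic, and facial control may erode. The fallback sets out from 14. Coupling with dimethylamine (EDC) gives the N,N-dimethylamide F3. Activation with Tf2O and 2,4,6-collidine in ClCH2CH2Cl generates a keteniminium ion, a far stronger electrophile than the ketene, which cyclises onto the same alkene to the cyclobutaniminium triflate F4. Aqueous NaHCO3 hydrolysis of F4 returns to the route at 17.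

3. Step 4. Hemiacetal formation and hydride transfer may be sluggish with the conjugated aldehyde, residual divalent samarium may cleave the α-selanyl ketone, or the acyl group may migrate. The fallback sets out from 6. Evans–Saksena reduction (Me4NBH(OAc)3, MeCN–AcOH, –30 °C) gives the anti-diol F5. Selective acylation of its less hindered allylic C5 hydroxyl with 3-methylbut-2-enoyl chloride and pyridine at –20 °C returns to the route at 8.

**Further compounds**

F1 | step 12 | 4-methylbenzenesulfonylhydrazone of 17 at the C6 ketone | C=C1C[C@H](O[Si](C)(C)C(C)(C)C)[C@@H]2C(=NNS(=O)(=O)c3ccc(C)cc3)[C@H]1[C@@]2(C)[C@H](OC(=O)C=C(C)C)C[C@@H](OC(=O)CC(C)C)C(C)(C)[Se]c1ccccc1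
F2 | step 12 | cyclised tricycle carrying the N′-tosylhydrazino group on C5 in place of hydrogen (otherwise as 21) | CC(C)=CC(=O)O[C@@H]1C[C@@H](OC(=O)CC(C)C)C(C)(C)[C@]2(NNS(=O)(=O)c4ccc(C)cc4)[C@H]3[C@@H](O[Si](C)(C)C(C)(C)C)CC(=C)[C@@H]2[C@]31C
F3 | step 10 | N,N-dimethylamide of acid 14 | CN(C)C(=O)/C=C(\C)C[C@H](O[Si](C)(C)C(C)(C)C)/C=C(\C)[C@H](OC(=O)C=C(C)C)C[C@@H](OC(=O)CC(C)C)C(C)(C)[Se]c1ccccc1
F4 | step 10 | N,N-dimethyliminium triflate of 17 at C6 | C=C1C[C@H](O[Si](C)(C)C(C)(C)C)[C@@H]2C(=[N+](C)C)[C@H]1[C@@]2(C)[C@H](OC(=O)C=C(C)C)C[C@@H](OC(=O)CC(C)C)C(C)(C)[Se]c1ccccc1.[O-]S(=O)(=O)C(F)(F)F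
F5 | step 4 | (3R,5R,6E)-8,8-dimethoxy-2,6-dimethyl-2-(phenylselanyl)oct-6-ene-3,5-diol | CC(C)([Se]c1ccccc1)[C@H](O)C[C@@H](O)/C(C)=C/C(OC)OC
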